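The dihydropyranone C ring is disconnected at C3–C4 and O1–C2. This exposes ring A as a salicylaldehyde (aldehyde carbon = C4, free phenol = O1, side chain already at the future C6) and C2–C3 plus ring B as a terminal aryl alkyne. In one pot, Rh-catalysed hydroacylation adds the aldehyde C–H across the alkyne (C3–C4), and a chiral bifunctional thiourea then closes the resulting 2'-hydroxychalcone by oxa-Michael addition (O1–C2), setting C2 as S. The step exploits the salicyloyl unit O1–C8a–C4a–C4(=O) embedded in rings A/C; only one phenol is free, so the 6-alkyl (not 8-alkyl) flavanone must result.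

Key step: step 10

Assumption (chemistry): the quinidine-derived thiourea is taken to give the 2S series, by analogy with its behaviour in closures of activated 2'-hydroxychalcone analogues; its quinine-derived pseudo-enantiomer is the direct replacement if the unactivated chalcone responds with the opposite sense.

Step 1
Reactants: 1 phloroglucinol (benzene-1,3,5-triol)
Product: 2 5-(triisopropylsilyloxy)benzene-1,3-diol
Conditions: 1 (3 equiv), TIPSCl (1 equiv), imidazole, DMF, 0 °C → rt
Reagents that add atoms: triisopropylsilyl chloride, CC(C)[Si](Cl)(C(C)C)C(C)C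
Why: Statistical mono-O-silylation (silyl ether formation) of the C3-symmetric triol should stop largely at one silyl group because 1 is used in threefold excess and is washed out with water, and the bulky TIPS ether marks the oxygen that becomes O1.

Step 2
Reactants: 2 5-(triisopropylsilyloxy)benzene-1,3-diol
Product: 3 [3,5-bis(methoxymethoxy)phenoxy]triisopropylsilane
Conditions: MOMCl (2.5 equiv), iPr2NEt, CH2Cl2, 0 °C → rt
Reagents that add atoms: chloromethyl methyl ether, COCCl
Why: Base-mediated O-alkylation with MOMCl (acetal ether formation) caps the two remaining phenols with groups that are strong ortho-directors for lithiation and survive organometallics, selenolate, fluoride and rhodium.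

Step 3
Reactants: 4 geranyl bromide, (2E)-1-bromo-3,7-dimethylocta-2,6-diene
Product: 5 3-[(3E)-5-bromo-3-methylpent-3-en-1-yl]-2,2-dimethyloxirane (6,7-epoxygeranyl bromide; racemic)
Conditions: mCPBA (1.0 equiv), CH2Cl2, −20 → 0 °C; cold NaHCO3 wash, used crude
Reagents that add atoms: mCPBA, OOC(=O)c1cccc(Cl)c1
Why: Prilezhaev epoxidation should take the electron-rich 6,7-alkene because the 2,3-alkene is deactivated by the allylic C–Br bond; the new stereocentre is racemic and is erased in step 5.

Step 4
Reactants: 3 [3,5-bis(methoxymethoxy)phenoxy]triisopropylsilane; 5 6,7-epoxygeranyl bromide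
Product: 8 triisopropyl{4-[(2E)-5-(3,3-dimethyloxiran-2-yl)-3-methylpent-2-en-1-yl]-3,5-bis(methoxymethoxy)phenoxy}silane (racemic), via aryllithium 6 (not isolated), via arylcopper 7 (not isolated)
Conditions: n-BuLi, THF, 0 °C; CuBr·SMe2, −78 → −40 °C; then 5, −78 → 0 °C
Reagents that add atoms: none
Why: Directed ortho-metalation occurs at the position flanked by both OMOM groups (cooperative coordination, the TIPS-flanked sites are shielded), and the derived arylcopper couples with the primary allylic bromide by SN2 substitution with retention of the 2E geometry while the epoxide is inert at low temperature.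

Step 5
Reactants: 8 the aryl epoxide from step 4
Product: 11 (3E,6E)-8-[2,6-bis(methoxymethoxy)-4-(triisopropylsilyloxy)phenyl]-2,6-dimethylocta-3,6-dien-2-ol, via hydroxy selenide 9 (not isolated), via selenoxide 10 (not isolated)
Conditions: PhSeSePh (0.6 equiv), NaBH4, EtOH, rt → 60 °C; then THF, pyridine, 30% H2O2 (excess), 0 °C → rt
Reagents that add atoms: none
Why: Sharpless–Lauer epoxide-to-allylic-alcohol transposition: phenylselenolate opens the epoxide at the less hindered secondary carbon, and syn-elimination of the selenoxide can only run toward C5' (C7' bears no hydrogen), which gives the tertiary alcohol and the E-disubstituted C5'=C6' alkene, with pyridine and excess peroxide scavenging electrophilic selenium.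

Step 6
Reactants: 11 the TIPS-protected tertiary allylic alcohol
Product: 12 4-[(2E,5E)-7-hydroxy-3,7-dimethylocta-2,5-dien-1-yl]-3,5-bis(methoxymethoxy)phenol
Conditions: TBAF (1.1 equiv), THF, 0 °C
Reagents that add atoms: none
Why: Fluoride-induced Si–O cleavage releases the single phenol (the future O1) while the MOM ethers, both alkenes and the tertiary alcohol are untouched.

Step 7
Reactants: 12 the symmetric phenol
Product: 14 6-hydroxy-3-[(2E,5E)-7-hydroxy-3,7-dimethylocta-2,5-dien-1-yl]-2,4-bis(methoxymethoxy)benzaldehyde, via salicyl alcohol 13 (not isolated)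
Conditions: MgCl2, Et3N, (CH2O)n, MeCN, 70 °C
Reagents that add atoms: paraformaldehyde (as formaldehyde), C=O
Why: Magnesium-mediated ortho-formylation (Casnati–Skattebøl) delivers formaldehyde within the magnesium phenoxide exclusively ortho to the free hydroxyl, the two ortho sites being equivalent by symmetry, and the hydroxymethyl intermediate is oxidised to the aldehyde by Oppenauer-type hydride transfer to a second formaldehyde, so the formyl group sits between the free OH and an OMOM group.

Step 8
Reactants: 15 vanillin (4-hydroxy-3-methoxybenzaldehyde)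
Product: 16 3-methoxy-4-(methoxymethoxy)benzaldehyde
Conditions: MOMCl, iPr2NEt, CH2Cl2, 0 °C → rt
Reagents that add atoms: chloromethyl methyl ether, COCCl
Why: O-alkylation of the vanillin phenol with MOMCl (acetal ether formation) is chosen so that all three phenol protecting groups fall in one final operation.

Step 9
Reactants: 16 3-methoxy-4-(methoxymethoxy)benzaldehyde
Product: 17 4-ethynyl-2-methoxy-1-(methoxymethoxy)benzene
Conditions: dimethyl (1-diazo-2-oxopropyl)phosphonate, K2CO3, MeOH, 0 °C → rt
Reagents that add atoms: Ohira–Bestmann reagent, COP(=O)(OC)C(=[N+]=[N-])C(C)=O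
Why: Seyferth–Gilbert homologation with the Ohira–Bestmann reagent converts the aldehyde into the terminal alkyne under mild carbonate conditions that MOM ethers tolerate.

Step 10
Reactants: 14 the salicylaldehyde; 17 the aryl alkyne (1.5 equiv)
Product: 19 (2S)-6-[(2E,5E)-7-hydroxy-3,7-dimethylocta-2,5-dien-1-yl]-2-[3-methoxy-4-(methoxymethoxy)phenyl]-5,7-bis(methoxymethoxy)chroman-4-one, via chalcone 18 (not isolated)
Conditions: [Rh(cod)Cl]2 (2.5 mol%), dppf (5 mol%), Na2CO3 (5 mol%), toluene, 80 °C; then −20 °C, quinidine-derived 3,5-bis(trifluoromethyl)phenyl thiourea (20 mol%), −20 → 0 °C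
Reagents that add atoms: none
Why: Phenoxide-directed oxidative addition of Rh(I) into the aldehyde C–H of 14 gives a five-membered acyl–Rh(III)–H chelate that hydrometalates the terminal alkyne of 17 and reductively eliminates to the (E)-2'-hydroxychalcone 18 (C3–C4 bond), after which the quinuclidine nitrogen of the thiourea catalyst activates the only free phenol while the thiourea hydrogen-bonds the enone carbonyl, and the phenol oxygen adds to the β-carbon (O1–C2 bond). The closest known reaction types are the tandem Rh-catalysed alkyne hydroacylation/oxa-Michael annulation of salicylaldehydes to chroman-4-ones and the amine-base-catalysed asymmetric cyclisation of 2'-hydroxychalcones to flavanones. The pyranone C ring is the only ring closed, by a 6-endo-trig intramolecular conjugate addition, so that overall the O1–C8a–C4a–C4 unit is annulated in a formal [4+2] sense onto the two alkyne carbons. The single new stereocentre C2 is set under catalyst control, the hydrogen-bonded ion pair exposing one enantiotopic face of the planar enone to give 2S, and the low temperature should keep the closure under kinetic control and suppress retro-Michael erosion. The step needs linear regioselectivity in the hydroacylation (acyl to the terminal alkyne carbon, favoured sterically and by the aryl substituent as with 1-arylalkynes), chemoselectivity for the alkyne over the tri- and disubstituted side-chain alkenes (unactivated internal alkenes should not insert), and closure through the correct oxygen, which is secured because the oxygen flanked by the side chain and the para oxygen are MOM-capped, so only the 6-alkylated flavanone can form.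

Step 11
Reactants: 19 the tris-MOM flavanone
Product: 21 tomentodiplacone B, (2S)-5,7-dihydroxy-2-(4-hydroxy-3-methoxyphenyl)-6-[(2E,5E)-7-hydroxy-3,7-dimethylocta-2,5-dien-1-yl]chroman-4-one, via tetrakis-TMS ether 20 (not isolated)
Conditions: TMSOTf (8 equiv), 2,2'-bipyridyl (12 equiv), MeCN, 0 °C → rt; then H2O, rt
Reagents that add atoms: none
Why: Silyl triflate/2,2'-bipyridyl cleavage of aryl MOM ethers proceeds through pyridinium-type intermediates to aryl TMS ethers that water hydrolyses in the same pot, so neither strong protic acid nor base touches the tertiary allylic alcohol, the ortho-allyl phenols or the base-labile C2 stereocentre.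

Compound list
1 | phloroglucinol (benzene-1,3,5-triol) | Oc1cc(O)cc(O)c1 | starting material
2 | 5-(triisopropylsilyloxy)benzene-1,3-diol | CC(C)[Si](Oc1cc(O)cc(O)c1)(C(C)C)C(C)C | intermediate
3 | [3,5-bis(methoxymethoxy)phenoxy]triisopropylsilane | COCOc1cc(OCOC)cc(O[Si](C(C)C)(C(C)C)C(C)C)c1 | intermediate
4 | geranyl bromide, (2E)-1-bromo-3,7-dimethylocta-2,6-diene | BrC/C=C(\C)CCC=C(C)C | starting material
5 | 3-[(3E)-5-bromo-3-methylpent-3-en-1-yl]-2,2-dimethyloxirane (6,7-epoxygeranyl bromide, racemic) | BrC/C=C(\C)CCC1OC1(C)C | intermediate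
6 | [2,6-bis(methoxymethoxy)-4-(triisopropylsilyloxy)phenyl]lithium (formed in situ) | [Li]c1c(OCOC)cc(O[Si](C(C)C)(C(C)C)C(C)C)cc1OCOC | intermediate
7 | [2,6-bis(methoxymethoxy)-4-(triisopropylsilyloxy)phenyl]copper (formed in situ) | [Cu]c1c(OCOC)cc(O[Si](C(C)C)(C(C)C)C(C)C)cc1OCOC | intermediate
8 | triisopropyl{4-[(2E)-5-(3,3-dimethyloxiran-2-yl)-3-methylpent-2-en-1-yl]-3,5-bis(methoxymethoxy)phenoxy}silane (racemic) | COCOc1cc(O[Si](C(C)C)(C(C)C)C(C)C)cc(OCOC)c1C/C=C(\C)CCC2OC2(C)C | intermediate
9 | (6E)-8-[2,6-bis(methoxymethoxy)-4-(triisopropylsilyloxy)phenyl]-2,6-dimethyl-3-(phenylselanyl)oct-6-en-2-ol (racemic, formed in situ) | COCOc1cc(O[Si](C(C)C)(C(C)C)C(C)C)cc(OCOC)c1C/C=C(\C)CCC([Se]c2ccccc2)C(C)(C)O | intermediate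
10 | the selenoxide of 9 (formed in situ) | COCOc1cc(O[Si](C(C)C)(C(C)C)C(C)C)cc(OCOC)c1C/C=C(\C)CCC([Se](=O)c2ccccc2)C(C)(C)O | intermediate
11 | (3E,6E)-8-[2,6-bis(methoxymethoxy)-4-(triisopropylsilyloxy)phenyl]-2,6-dimethylocta-3,6-dien-2-ol | COCOc1cc(O[Si](C(C)C)(C(C)C)C(C)C)cc(OCOC)c1C/C=C(\C)C/C=C/C(C)(C)O | intermediate
12 | 4-[(2E,5E)-7-hydroxy-3,7-dimethylocta-2,5-dien-1-yl]-3,5-bis(methoxymethoxy)phenol | COCOc1cc(O)cc(OCOC)c1C/C=C(\C)C/C=C/C(C)(C)O | intermediate
13 | 2-(hydroxymethyl)-4-[(2E,5E)-7-hydroxy-3,7-dimethylocta-2,5-dien-1-yl]-3,5-bis(methoxymethoxy)phenol (formed in situ as its magnesium salt) | COCOc1cc(O)c(CO)c(OCOC)c1C/C=C(\C)C/C=C/C(C)(C)O | intermediate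
14 | 6-hydroxy-3-[(2E,5E)-7-hydroxy-3,7-dimethylocta-2,5-dien-1-yl]-2,4-bis(methoxymethoxy)benzaldehyde | COCOc1cc(O)c(C=O)c(OCOC)c1C/C=C(\C)C/C=C/C(C)(C)O | intermediate
15 | vanillin (4-hydroxy-3-methoxybenzaldehyde) | O=Cc1ccc(O)c(OC)c1 | starting material
16 | 3-methoxy-4-(methoxymethoxy)benzaldehyde | O=Cc1ccc(OCOC)c(OC)c1 | intermediate
17 | 4-ethynyl-2-methoxy-1-(methoxymethoxy)benzene | C#Cc1ccc(OCOC)c(OC)c1 | intermediate
18 | (2E)-1-{6-hydroxy-3-[(2E,5E)-7-hydroxy-3,7-dimethylocta-2,5-dien-1-yl]-2,4-bis(methoxymethoxy)phenyl}-3-[3-methoxy-4-(methoxymethoxy)phenyl]prop-2-en-1-one (formed in situ) | COCOc1cc(O)c(C(=O)/C=C/c2ccc(OCOC)c(OC)c2)c(OCOC)c1C/C=C(\C)C/C=C/C(C)(C)O | intermediate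
19 | (2S)-6-[(2E,5E)-7-hydroxy-3,7-dimethylocta-2,5-dien-1-yl]-2-[3-methoxy-4-(methoxymethoxy)phenyl]-5,7-bis(methoxymethoxy)chroman-4-one | COc1cc([C@@H]2CC(=O)c3c(cc(OCOC)c(C/C=C(\C)C/C=C/C(C)(C)O)c3OCOC)O2)ccc1OCOC | intermediate
20 | (2S)-flavanone carrying trimethylsilyl ethers at O5, O7, O4' and the side-chain tertiary oxygen (formed in situ) | COc1cc([C@@H]2CC(=O)c3c(cc(O[Si](C)(C)C)c(C/C=C(\C)C/C=C/C(C)(C)O[Si](C)(C)C)c3O[Si](C)(C)C)O2)ccc1O[Si](C)(C)C | intermediate
21 | tomentodiplacone B, (2S)-5,7-dihydroxy-2-(4-hydroxy-3-methoxyphenyl)-6-[(2E,5E)-7-hydroxy-3,7-dimethylocta-2,5-dien-1-yl]chroman-4-one | COc1cc([C@@H]2CC(=O)c3c(cc(O)c(C/C=C(\C)C/C=C/C(C)(C)O)c3O)O2)ccc1O | target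

Total step count: 11.
Longest linear sequence: 8 steps (steps 1, 2, 4, 5, 6, 7, 10, 11, from phloroglucinol); step 3 and steps 8–9 are side branches.

Steps most likely to fail

Step 10. The hydroacylation may run with branched (Markovnikov) regiochemistry or lose alkyne to rhodium-mediated oligomerisation. Rh–H may also migrate the skipped diene into conjugation. The closure of an unactivated chalcone may proceed with weak facial discrimination or erode by retro-Michael reaction. The fallback sets out from 14 and 16 and comes back at 19; it assembles the skeleton by Grignard addition and Claisen–Schmidt condensation and obtains the stereocentre by resolution instead of induction. Excess MeMgBr (THF, −78 → 0 °C) should add to 14 to give 1-{6-hydroxy-3-[(2E,5E)-7-hydroxy-3,7-dimethylocta-2,5-dien-1-yl]-2,4-bis(methoxymethoxy)phenyl}ethanol F1. Activated MnO2 in CH2Cl2 should oxidise it to the corresponding 2'-hydroxyacetophenone F2. Condensation of F2 with aldehyde 16 (KOH, EtOH, rt) should give chalcone 18, now isolated and purified. NaOAc in refluxing EtOH should close it to the racemic tris-MOM flavanone F3. Kinetic resolution by asymmetric transfer hydrogenation (RuCl(p-cymene)[(R,R)-TsDPEN], HCO2H/Et3N) should then reduce the 2R enantiomer to the cis-(2R,4R)-flavan-4-ol F4 and leave (2S)-19, which is separated by chromatography.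

Step 11. The tertiary allylic alcohol may ionise, or the liberated 5- and 7-phenols may add to the C2'=C3' alkene (chroman formation) during the triflate-rich hydrolytic stage. Cleavage of the hindered, chelated 5-O-MOM group may also stay incomplete. The fallback sets out from 19 and comes back at 21; it separates acetal cleavage from phenol release, so that the phenols are freed by fluoride and not by hydrolysis. TESOTf/2,2'-bipyridyl (CH2Cl2, 0 °C → rt) should trans-protect 19 to the isolable, neutral (2S)-flavanone tetrakis(triethylsilyl) ether F5 (O5, O7, O4' and the tertiary oxygen). Buffered fluoride (HF·pyridine with excess pyridine, THF, 0 °C) should then cleave all four Si–O bonds to give 21.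

Step 5. Electrophilic selenium species released in the selenoxide elimination may attack the very electron-rich trioxygenated arene or the C2'=C3' alkene, and the aryl silyl ether may be lost under the selenolate conditions. The fallback sets out from 3 and comes back at 11; it carries out the epoxide-to-allylic-alcohol transposition on the side-chain fragment before the arene is present. Purchased geranyl acetate F6 should be epoxidised (mCPBA, CH2Cl2, 0 °C) to 6,7-epoxygeranyl acetate F7. PhSeSePh/NaBH4 in EtOH followed by H2O2 should convert F7 into (2E,5E)-7-hydroxy-3,7-dimethylocta-2,5-dien-1-yl acetate F8. Compound 3 is lithiated as in step 4 (aryllithium 6) and quenched with 2-isopropoxy-4,4,5,5-tetramethyl-1,3,2-dioxaborolane to give the arylboronic pinacol ester F9. A Pd-catalysed allyl–aryl Suzuki coupling of F9 with F8 (Pd2(dba)3/SPhos, K3PO4, THF–H2O, 50 °C), which tolerates the free tertiary alcohol and should couple at the less hindered allyl terminus, gives 11.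

Further compounds
F1 | step 10 | 1-{6-hydroxy-3-[(2E,5E)-7-hydroxy-3,7-dimethylocta-2,5-dien-1-yl]-2,4-bis(methoxymethoxy)phenyl}ethanol (racemic) | COCOc1cc(O)c(C(C)O)c(OCOC)c1C/C=C(\C)C/C=C/C(C)(C)O
F2 | step 10 | 1-{6-hydroxy-3-[(2E,5E)-7-hydroxy-3,7-dimethylocta-2,5-dien-1-yl]-2,4-bis(methoxymethoxy)phenyl}ethanone | COCOc1cc(O)c(C(C)=O)c(OCOC)c1C/C=C(\C)C/C=C/C(C)(C)O
F3 | step 10 | racemic 6-[(2E,5E)-7-hydroxy-3,7-dimethylocta-2,5-dien-1-yl]-2-[3-methoxy-4-(methoxymethoxy)phenyl]-5,7-bis(methoxymethoxy)chroman-4-one | COc1cc(C2CC(=O)c3c(cc(OCOC)c(C/C=C(\C)C/C=C/C(C)(C)O)c3OCOC)O2)ccc1OCOC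
F4 | step 10 | (2R,4R)-6-[(2E,5E)-7-hydroxy-3,7-dimethylocta-2,5-dien-1-yl]-2-[3-methoxy-4-(methoxymethoxy)phenyl]-5,7-bis(methoxymethoxy)chroman-4-ol | COc1cc([C@H]2C[C@@H](O)c3c(cc(OCOC)c(C/C=C(\C)C/C=C/C(C)(C)O)c3OCOC)O2)ccc1OCOC
F5 | step 11 | (2S)-2-[3-methoxy-4-(triethylsilyloxy)phenyl]-5,7-bis(triethylsilyloxy)-6-[(2E,5E)-3,7-dimethyl-7-(triethylsilyloxy)octa-2,5-dien-1-yl]chroman-4-one | COc1cc([C@@H]2CC(=O)c3c(cc(O[Si](CC)(CC)CC)c(C/C=C(\C)C/C=C/C(C)(C)O[Si](CC)(CC)CC)c3O[Si](CC)(CC)CC)O2)ccc1O[Si](CC)(CC)CC
F6 | step 5 | geranyl acetate (purchased) | CC(=O)OC/C=C(\C)CCC=C(C)C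
F7 | step 5 | 6,7-epoxygeranyl acetate (racemic) | CC(=O)OC/C=C(\C)CCC1OC1(C)C
F8 | step 5 | (2E,5E)-7-hydroxy-3,7-dimethylocta-2,5-dien-1-yl acetate | CC(=O)OC/C=C(\C)C/C=C/C(C)(C)O
F9 | step 5 | 2-[2,6-bis(methoxymethoxy)-4-(triisopropylsilyloxy)phenyl]-4,4,5,5-tetramethyl-1,3,2-dioxaborolane | COCOc1cc(O[Si](C(C)C)(C(C)C)C(C)C)cc(OCOC)c1B2OC(C)(C)C(C)(C)O2
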